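**Retrosynthetic overview**
- The target is a (2R,3R)-trans-3-O-methyl dihydroflavonol. The strategy rests on ring C: O1 and C4 are ortho substituents of ring A, and C2–C3 is a two-carbon unit carrying ring B on C2 and an oxygen on C3.
- Ring C is cut at O1–C2 and C3–C4. This gives a ring-A salicylaldehyde 5 (reacting as its 4-methoxy o-quinone methide) and a ring-B (E)-enol acetate 10, joined by an acid-catalysed asymmetric hetero-[4+2]. Ring C is the only ring formed; rings A and B are bought as arenes.
- 5 comes from syringaldehyde (benzylation, Baeyer–Villiger, ortho-formylation). 10 comes from 2,3-dihydroxy-4-methoxybenzaldehyde (benzylation, one-carbon homologation, enol acetylation).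
- Endgame: C3 acetate to methyl ether, C4–OMe oxidised to C4=O (erasing C4), hydrogenolysis, chelation-directed 5-O-demethylation.

Key step: step 7

Assumption: the sense of induction of TRIP cannot be predicted for this new substrate class. Whichever antipode of the acid delivers the (2R,3S) adduct would be used.

**Route**

Step 1
Reactants: 1 syringaldehyde (4-hydroxy-3,5-dimethoxybenzaldehyde)
Product: 2 4-(benzyloxy)-3,5-dimethoxybenzaldehyde
Conditions: BnBr, K2CO3, DMF, 60 °C
Reagents that add atoms: benzyl bromide, BrCc1ccccc1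
Why: Williamson ether synthesis on the only phenol, which alkylates readily in DMF despite its two flanking methoxy groups.

Step 2
Reactants: 2 4-(benzyloxy)-3,5-dimethoxybenzaldehyde
Product: 4 4-(benzyloxy)-3,5-dimethoxyphenol, via aryl formate 3 (not isolated)
Conditions: mCPBA, CH2Cl2, rt; NaHCO3 wash; then K2CO3 (cat.), MeOH, rt
Reagents that add atoms: mCPBA (3-chloroperbenzoic acid), OOC(=O)c1cccc(Cl)c1
Why: Baeyer–Villiger (Dakin-type) oxidation in which the electron-rich aryl group migrates to give formate 3, which mild methanolysis cleaves to the phenol without touching the benzyl ether.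

Step 3
Reactants: 4 4-(benzyloxy)-3,5-dimethoxyphenol
Product: 5 3-(benzyloxy)-6-hydroxy-2,4-dimethoxybenzaldehyde
Conditions: MgCl2, Et3N, (CH2O)n, MeCN, reflux
Reagents that add atoms: paraformaldehyde (as formaldehyde), C=O
Why: Magnesium-mediated ortho-formylation (Casnati–Skattebøl) delivers formaldehyde only ortho to the phenoxide; the two ortho positions are equivalent and the para position is blocked, so a single regioisomer can form.

Step 4
Reactants: 6 2,3-dihydroxy-4-methoxybenzaldehyde
Product: 7 2,3-bis(benzyloxy)-4-methoxybenzaldehyde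
Conditions: BnBr (excess), K2CO3, DMF, 70 °C
Reagents that add atoms: benzyl bromide, BrCc1ccccc1
Why: Double Williamson etherification; the chelated 2-OH needs warming, but both phenols should be benzylated with excess reagent.

Step 5
Reactants: 7 2,3-bis(benzyloxy)-4-methoxybenzaldehyde
Product: 9 2-[2,3-bis(benzyloxy)-4-methoxyphenyl]acetaldehyde, via methyl enol ether 8 (not isolated)
Conditions: MeOCH2PPh3Cl, KOtBu, THF, 0 °C → rt; then 2 M HCl, THF, 50 °C
Reagents that add atoms: (methoxymethyl)triphenylphosphonium chloride, COC[P+](c1ccccc1)(c1ccccc1)c1ccccc1.[Cl-]; water, O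
Why: Wittig methoxymethylenation gives enol ether 8 (geometry irrelevant), and its acid hydrolysis unmasks the homologated aldehyde; aryl benzyl ethers tolerate dilute acid, and the sensitive aldehyde is used without storage.

Step 6
Reactants: 9 2-[2,3-bis(benzyloxy)-4-methoxyphenyl]acetaldehyde
Product: 10 (E)-2-[2,3-bis(benzyloxy)-4-methoxyphenyl]ethenyl acetate
Conditions: Ac2O, KOAc, 120 °C; E isomer isolated by chromatography or crystallisation
Reagents that add atoms: acetic anhydride, CC(=O)OC(C)=O
Why: Enol ester formation by O-acetylation of the aldehyde enolate under equilibrating conditions, where the E isomer is expected to be favoured and is freed from the Z isomer by purification; no stereocentre is formed.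

Step 7
Reactants: 5 3-(benzyloxy)-6-hydroxy-2,4-dimethoxybenzaldehyde; 10 (E)-2-[2,3-bis(benzyloxy)-4-methoxyphenyl]ethenyl acetate; 11 trimethyl orthoformate
Product: 14 (2R,3S,4RS)-6-(benzyloxy)-2-[2,3-bis(benzyloxy)-4-methoxyphenyl]-4,5,7-trimethoxy-3,4-dihydro-2H-chromen-3-yl acetate (2,3-trans; both C4 epimers), via dimethyl acetal 12 (not isolated), via methoxy o-quinone methide 13 (not isolated)
Conditions: TRIP [3,3'-bis(2,4,6-triisopropylphenyl)-1,1'-binaphthyl-2,2'-diyl hydrogen phosphate] (10 mol %, as the enantiomer that leads to the 2R,3S series), 5 Å MS, toluene, –20 °C → rt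
Reagents that add atoms: none
Why: Proposed new method: the phosphoric acid and orthoformate 11 turn aldehyde 5 into acetal 12, which loses methanol to the 4-methoxy o-quinone methide 13; protonated, this is an oxocarbenium ion paired with the chiral phosphate, which also hydrogen-bonds the phenol, and it is attacked at the methide carbon by the acetoxy-bearing carbon of 10 (C3–C4) before the phenol oxygen captures the benzylic cation (O1–C2). The closest known reaction types are the acid-promoted three-component coupling of salicylaldehydes, orthoformates and styrenes to 2-aryl-4-alkoxychromans and the chiral phosphoric acid catalysed [4+2] cycloadditions of aryl-substituted o-quinone methides with styrenes; an enol ester partner and enantiocontrol on an alkoxy-substituted methide are not known. Ring C closes in an intermolecular inverse-demand hetero-[4+2] mode, asynchronous, its second bond being a six-membered O-to-cation closure. The step needs regioselectivity, secured by the substrate: the 2,3-bis(benzyloxy)-4-methoxyphenyl group stabilises charge at C2 far better than the acetoxy group could at C3, so the normal enol ester polarity is overridden. C3 is fixed irreversibly in the C–C bond formation by the phosphate-shielded face of the ion pair; C2 follows C3 as 2,3-trans through anchimeric shielding by the neighbouring acetate and through re-ionisation of the donor-activated benzylic C2–O1 bond to the diequatorial isomer. C4 forms as a mixture, which is harmless because it later becomes the carbonyl carbon.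

Step 8
Reactants: 14 (2R,3S,4RS)-chroman-3-yl acetate
Product: 15 (2R,3S,4RS)-6-(benzyloxy)-2-[2,3-bis(benzyloxy)-4-methoxyphenyl]-4,5,7-trimethoxy-3,4-dihydro-2H-chromen-3-ol
Conditions: K2CO3, MeOH–THF, rt
Reagents that add atoms: none
Why: Base-catalysed transesterification (Zemplén-type) of the secondary acetate; the molecule has no acidic C–H, so C2 and C3 are untouched.

Step 9
Reactants: 15 (2R,3S,4RS)-chroman-3-ol
Product: 16 (2R,3S,4RS)-6-(benzyloxy)-2-[2,3-bis(benzyloxy)-4-methoxyphenyl]-3,4,5,7-tetramethoxy-3,4-dihydro-2H-chromene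
Conditions: NaH, MeI, THF–DMF, 0 °C → rt
Reagents that add atoms: iodomethane, CI
Why: Williamson methylation of the secondary alkoxide, the only nucleophilic site; benzyl and methyl ethers are inert and no stereocentre can epimerise.

Step 10
Reactants: 16 (2R,3S,4RS)-3,4,5,7-tetramethoxychroman
Product: 17 (2R,3R)-6-(benzyloxy)-2-[2,3-bis(benzyloxy)-4-methoxyphenyl]-3,5,7-trimethoxy-2,3-dihydro-4H-chromen-4-one
Conditions: DDQ, CH2Cl2–H2O, 0 °C → rt
Reagents that add atoms: water, O
Why: DDQ abstracts hydride from C4–H, benzylic to the tetra-oxygenated ring A and α to oxygen (the mechanism of oxidative p-methoxybenzyl ether cleavage), and water converts the oxocarbenium ion via its hemiketal into the aryl ketone, so both C4 epimers converge; C2 and C3 keep their geometry, the C3 descriptor changing from S to R only because C4 gains CIP priority.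

Step 11
Reactants: 17 (2R,3R)-tribenzyl flavanone
Product: 18 (2R,3R)-2-(2,3-dihydroxy-4-methoxyphenyl)-6-hydroxy-3,5,7-trimethoxy-2,3-dihydro-4H-chromen-4-one
Conditions: H2 (1 atm), 10% Pd/C, EtOAc–MeOH, rt
Reagents that add atoms: none
Why: Catalytic hydrogenolysis of the three aryl benzyl ethers; the donor-deactivated aryl ketone and the C2–O1 bond should survive balloon pressure with monitoring, and neutral conditions leave C2 and C3 intact.

Step 12
Reactants: 18 (2R,3R)-5-O-methyl triphenol
Product: 19 (2R,3R)-2-(2,3-dihydroxy-4-methoxyphenyl)-5,6-dihydroxy-3,7-dimethoxy-2,3-dihydro-4H-chromen-4-one (target)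
Conditions: BCl3 (1 M in CH2Cl2, excess), CH2Cl2, –78 → 0 °C; then H2O; under argon
Reagents that add atoms: none
Why: Chelation-directed Lewis-acid demethylation: boron bound to the C4 carbonyl and the 6-oxygen activates only the peri 5-OMe toward chloride attack, the known selectivity for 5-methoxyflavanones; the 7-, 4'- and aliphatic 3-methyl ethers lack this assistance, and low temperature preserves C2 and C3.

**Compound list**
1 | syringaldehyde | COc1cc(C=O)cc(OC)c1O | starting material
2 | 4-(benzyloxy)-3,5-dimethoxybenzaldehyde | COc1cc(C=O)cc(OC)c1OCc1ccccc1 | intermediate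
3 | 4-(benzyloxy)-3,5-dimethoxyphenyl formate | COc1cc(OC=O)cc(OC)c1OCc1ccccc1 | intermediate
4 | 4-(benzyloxy)-3,5-dimethoxyphenol | COc1cc(O)cc(OC)c1OCc1ccccc1 | intermediate
5 | 3-(benzyloxy)-6-hydroxy-2,4-dimethoxybenzaldehyde | COc1cc(O)c(C=O)c(OC)c1OCc1ccccc1 | intermediate
6 | 2,3-dihydroxy-4-methoxybenzaldehyde | COc1ccc(C=O)c(O)c1O | starting material
7 | 2,3-bis(benzyloxy)-4-methoxybenzaldehyde | COc1ccc(C=O)c(OCc2ccccc2)c1OCc1ccccc1 | intermediate
8 | 2,3-bis(benzyloxy)-1-methoxy-4-(2-methoxyethenyl)benzene (E/Z mixture) | COC=Cc1ccc(OC)c(OCc2ccccc2)c1OCc1ccccc1 | intermediate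
9 | 2-[2,3-bis(benzyloxy)-4-methoxyphenyl]acetaldehyde | COc1ccc(CC=O)c(OCc2ccccc2)c1OCc1ccccc1 | intermediate
10 | (E)-2-[2,3-bis(benzyloxy)-4-methoxyphenyl]ethenyl acetate | COc1ccc(/C=C/OC(C)=O)c(OCc2ccccc2)c1OCc1ccccc1 | intermediate
11 | trimethyl orthoformate | COC(OC)OC | starting material
12 | 4-(benzyloxy)-2-(dimethoxymethyl)-3,5-dimethoxyphenol | COc1cc(O)c(C(OC)OC)c(OC)c1OCc1ccccc1 | intermediate
13 | 4-(benzyloxy)-3,5-dimethoxy-6-(methoxymethylidene)cyclohexa-2,4-dien-1-one | COC=C1C(=O)C=C(OC)C(OCc2ccccc2)=C1OC | intermediate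
14 | (2R,3S,4RS)-6-(benzyloxy)-2-[2,3-bis(benzyloxy)-4-methoxyphenyl]-4,5,7-trimethoxy-3,4-dihydro-2H-chromen-3-yl acetate | COc1ccc([C@H]2Oc3cc(OC)c(OCc4ccccc4)c(OC)c3C(OC)[C@@H]2OC(C)=O)c(OCc2ccccc2)c1OCc1ccccc1 | intermediate
15 | (2R,3S,4RS)-6-(benzyloxy)-2-[2,3-bis(benzyloxy)-4-methoxyphenyl]-4,5,7-trimethoxy-3,4-dihydro-2H-chromen-3-ol | COc1ccc([C@H]2Oc3cc(OC)c(OCc4ccccc4)c(OC)c3C(OC)[C@@H]2O)c(OCc2ccccc2)c1OCc1ccccc1 | intermediate
16 | (2R,3S,4RS)-6-(benzyloxy)-2-[2,3-bis(benzyloxy)-4-methoxyphenyl]-3,4,5,7-tetramethoxy-3,4-dihydro-2H-chromene | COc1ccc([C@H]2Oc3cc(OC)c(OCc4ccccc4)c(OC)c3C(OC)[C@@H]2OC)c(OCc2ccccc2)c1OCc1ccccc1 | intermediate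
17 | (2R,3R)-6-(benzyloxy)-2-[2,3-bis(benzyloxy)-4-methoxyphenyl]-3,5,7-trimethoxy-2,3-dihydro-4H-chromen-4-one | COc1ccc([C@H]2Oc3cc(OC)c(OCc4ccccc4)c(OC)c3C(=O)[C@@H]2OC)c(OCc2ccccc2)c1OCc1ccccc1 | intermediate
18 | (2R,3R)-2-(2,3-dihydroxy-4-methoxyphenyl)-6-hydroxy-3,5,7-trimethoxy-2,3-dihydro-4H-chromen-4-one | COc1ccc([C@H]2Oc3cc(OC)c(O)c(OC)c3C(=O)[C@@H]2OC)c(O)c1O | intermediate
19 | (2R,3R)-2-(2,3-dihydroxy-4-methoxyphenyl)-5,6-dihydroxy-3,7-dimethoxy-2,3-dihydro-4H-chromen-4-one | COc1ccc([C@H]2Oc3cc(OC)c(O)c(O)c3C(=O)[C@@H]2OC)c(O)c1O | target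

**Step count**
Total: 12 steps. Longest linear sequence: 9 steps (steps 1–3 or 4–6, then 7–12).

**Steps most likely to fail**

1. Step 7 (new method). Four things may go wrong:
- The weak chiral acid may fail to turn over: slow acetalisation and ionisation of the very electron-rich aldehyde, or catalyst alkylation by the orthoformate. The first variation would be the more acidic N-triflyl phosphoramide of the same backbone (enantiomer chosen for the configuration of 14).
- The enol ester may react with its normal polarity through the aryl-bearing carbon, giving the 3-aryl regioisomer.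
- Facial selectivity at C3 may be poor. It would be assayed at ketone 17, once C4 is gone, and upgraded there by crystallisation if needed.
- Equilibration to the 2,3-trans isomer may be incomplete.

Fallback, known chemistry, from 5 and 7 back to 17 (replacing steps 7–10):
- Phenol 5 would be protected (MOMCl, iPr2NEt) as 3-(benzyloxy)-2,4-dimethoxy-6-(methoxymethoxy)benzaldehyde F1.
- MeMgBr would give the carbinol 1-[3-(benzyloxy)-2,4-dimethoxy-6-(methoxymethoxy)phenyl]ethan-1-ol F2.
- Dess–Martin oxidation would give the acetophenone 1-[3-(benzyloxy)-2,4-dimethoxy-6-(methoxymethoxy)phenyl]ethan-1-one F3.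
- Claisen–Schmidt condensation of F3 with 7 (KOH, EtOH) would give the chalcone (E)-1-[3-(benzyloxy)-2,4-dimethoxy-6-(methoxymethoxy)phenyl]-3-[2,3-bis(benzyloxy)-4-methoxyphenyl]prop-2-en-1-one F4.
- Julia–Colonna epoxidation (poly-L-leucine, urea–H2O2, DBU, THF) is expected to give the epoxide [(2R,3S)-3-[2,3-bis(benzyloxy)-4-methoxyphenyl]oxiran-2-yl][3-(benzyloxy)-2,4-dimethoxy-6-(methoxymethoxy)phenyl]methanone F5.
- HCl in MeOH would remove the MOM group, and the freed phenol would open the epoxide at its benzylic carbon with inversion. This should give the trans dihydroflavonol (2R,3R)-6-(benzyloxy)-2-[2,3-bis(benzyloxy)-4-methoxyphenyl]-3-hydroxy-5,7-dimethoxy-2,3-dihydro-4H-chromen-4-one F6.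
- Purdie methylation (MeI, Ag2O) of F6 would give 17.

2. Step 10. Three things may go wrong:
- Hydride abstraction may be slow for the C4 epimer whose C–H lies near the arene plane.
- Hydride may be lost instead from the C2 benzylic ether position (ring B is a p-methoxybenzyl-type donor), leading to ring C cleavage.
- Benzyl ethers may be lost oxidatively.

Fallback, from 16 back to 17: the doubly donor-activated benzylic methyl ether would be solvolysed with aqueous acid (TFA, THF–H2O) to the alcohol (2R,3S,4RS)-6-(benzyloxy)-2-[2,3-bis(benzyloxy)-4-methoxyphenyl]-3,5,7-trimethoxy-3,4-dihydro-2H-chromen-4-ol F7. Dess–Martin periodinane would then oxidise F7 to 17.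

3. Step 6. The acetylation may give poor E/Z selectivity, and the electron-rich arylacetaldehyde may undergo aldol self-condensation on heating.

Fallback, from 7 back to 10 (bypassing 9): Claisen–Schmidt condensation of 7 with acetone (NaOH, acetone–H2O) would give (E)-4-[2,3-bis(benzyloxy)-4-methoxyphenyl]but-3-en-2-one F8. Buffered Baeyer–Villiger oxidation (mCPBA, Na2HPO4, CH2Cl2, limiting peracid) would then give 10, since the styryl group migrates with retention of the E geometry.

**Further compounds**
F1 | step 7 | 3-(benzyloxy)-2,4-dimethoxy-6-(methoxymethoxy)benzaldehyde | COCOc1cc(OC)c(OCc2ccccc2)c(OC)c1C=O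
F2 | step 7 | 1-[3-(benzyloxy)-2,4-dimethoxy-6-(methoxymethoxy)phenyl]ethan-1-ol (racemic) | COCOc1cc(OC)c(OCc2ccccc2)c(OC)c1C(C)O
F3 | step 7 | 1-[3-(benzyloxy)-2,4-dimethoxy-6-(methoxymethoxy)phenyl]ethan-1-one | COCOc1cc(OC)c(OCc2ccccc2)c(OC)c1C(C)=O
F4 | step 7 | (E)-1-[3-(benzyloxy)-2,4-dimethoxy-6-(methoxymethoxy)phenyl]-3-[2,3-bis(benzyloxy)-4-methoxyphenyl]prop-2-en-1-one | COCOc1cc(OC)c(OCc2ccccc2)c(OC)c1C(=O)/C=C/c1ccc(OC)c(OCc2ccccc2)c1OCc1ccccc1
F5 | step 7 | [(2R,3S)-3-[2,3-bis(benzyloxy)-4-methoxyphenyl]oxiran-2-yl][3-(benzyloxy)-2,4-dimethoxy-6-(methoxymethoxy)phenyl]methanone | COCOc1cc(OC)c(OCc2ccccc2)c(OC)c1C(=O)[C@@H]1O[C@H]1c1ccc(OC)c(OCc2ccccc2)c1OCc1ccccc1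
F6 | step 7 | (2R,3R)-6-(benzyloxy)-2-[2,3-bis(benzyloxy)-4-methoxyphenyl]-3-hydroxy-5,7-dimethoxy-2,3-dihydro-4H-chromen-4-one | COc1ccc([C@H]2Oc3cc(OC)c(OCc4ccccc4)c(OC)c3C(=O)[C@@H]2O)c(OCc2ccccc2)c1OCc1ccccc1
F7 | step 10 | (2R,3S,4RS)-6-(benzyloxy)-2-[2,3-bis(benzyloxy)-4-methoxyphenyl]-3,5,7-trimethoxy-3,4-dihydro-2H-chromen-4-ol | COc1ccc([C@H]2Oc3cc(OC)c(OCc4ccccc4)c(OC)c3C(O)[C@@H]2OC)c(OCc2ccccc2)c1OCc1ccccc1
F8 | step 6 | (E)-4-[2,3-bis(benzyloxy)-4-methoxyphenyl]but-3-en-2-one | COc1ccc(/C=C/C(C)=O)c(OCc2ccccc2)c1OCc1ccccc1
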